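The ten-membered ring is disconnected through its 1,5-diene C10=C1–C2–C3–C4=C5: a [3,3] shift that forms C2–C3 and breaks C5–C10 maps the germacrane ring onto the cyclohexane C5–C6–C7–C8–C9–C10. In one operation the anionic oxy-Cope rearrangement opens that cyclohexane to the cyclodecadiene, sets both ring-trans olefins and leaves a regiodefined C1=C10 enolate, trapped as the triflate that later receives C14. The precursor is an all-equatorial cyclohexanol: vinyl and axial OH on C10, a 3-PMB-oxyprop-1-en-2-yl group on C5, OTBS on C6, a 2-(TBS-oxy)ethyl arm on C7 and OTES on C8, so the C6–C8 stereotriad exists before the macrocycle does.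

Key step: step 15

Remark: germacrane numbering is used for all intermediates; both ring olefins are ring-trans (C9 anti to C2, C3 anti to C6), which by CIP makes the C10 enol triflate (1(10)Z,4Z), not E,E, and the target (1(10)E,4Z); aldehyde 1 is assumed to be a catalogue item (otherwise one oxidation of 4-(TBS-oxy)butan-1-ol).

Step 1
Reactants: 1 4-(tert-butyldimethylsilyloxy)butanal; 2 but-3-en-2-one (methyl vinyl ketone)
Product: 3 (R)-2-[2-(TBS-oxy)ethyl]-5-oxohexanal
Conditions: (R)-2-[methoxy(diphenyl)methyl]pyrrolidine (5 mol%), ethyl 3,4-dihydroxybenzoate (20 mol%), neat, 4 °C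
Reagents that add atoms: none
Why: Enamine-catalysed Michael addition in which the bulky group of the (R)-prolinol ether shields one face of the E-enamine of 1, so that the enone adds to the other face and C7 is set as R.

Step 2
Reactants: 3 (R)-2-[2-(TBS-oxy)ethyl]-5-oxohexanal
Product: 4 (R)-4-[2-(TBS-oxy)ethyl]cyclohex-2-en-1-one
Conditions: LiOH·H2O (cat.), i-PrOH, rt
Reagents that add atoms: none
Why: Intramolecular aldol condensation of the methyl ketone onto the aldehyde under mild base should close the cyclohexenone (C9=C8) faster than the C7 centre epimerises.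

Step 3
Reactants: 4 (R)-4-[2-(TBS-oxy)ethyl]cyclohex-2-en-1-one
Product: 6 (3S,4R)-3-hydroxy-4-[2-(TBS-oxy)ethyl]cyclohexan-1-one (OH trans to the side chain), via β-boryl ketone 5 (not isolated)
Conditions: CuCl (5 mol%), DPEphos, NaOt-Bu (cat.), B2pin2, MeOH, THF, rt; then NaBO3·4H2O, THF/H2O, rt
Reagents that add atoms: sodium perborate, O[B-]1(O)OO[B-](O)(O)OO1.[Na+].[Na+]
Why: Copper-catalysed conjugate borylation should place boron on C8 anti to the adjacent C7 side chain (the trans-3,4 preference of 4-substituted cyclohexenones), and the stereoretentive C–B oxidation turns it into the C8 hydroxyl.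

Step 4
Reactants: 6 (3S,4R)-3-hydroxy-4-[2-(TBS-oxy)ethyl]cyclohexan-1-one
Product: 7 (3S,4R)-3-(triethylsilyloxy)-4-[2-(TBS-oxy)ethyl]cyclohexan-1-one
Conditions: TESCl, imidazole, CH2Cl2, 0 °C
Reagents that add atoms: chlorotriethylsilane, CC[Si](Cl)(CC)CC
Why: Routine silylation of the secondary aldol hydroxyl, with TES chosen because it can later be removed beside the hindered secondary TBS ether at C6.

Step 5
Reactants: 7 (3S,4R)-3-(triethylsilyloxy)-4-[2-(TBS-oxy)ethyl]cyclohexan-1-one
Product: 9 (4S,5S)-5-(triethylsilyloxy)-4-[2-(TBS-oxy)ethyl]cyclohex-2-en-1-one, via lithium enolate 8 (not isolated)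
Conditions: LDA, THF, −78 °C; then N-tert-butylbenzenesulfinimidoyl chloride, −78 °C
Reagents that add atoms: none
Why: Kinetic deprotonation of a β-silyloxy ketone should occur at the α-CH2 remote from the oxygen-bearing carbon (C5), and the enolate is dehydrogenated in the Mukaiyama sulfinimidoyl chloride reaction to the C5=C6 enone.

Step 6
Reactants: 9 (4S,5S)-5-(triethylsilyloxy)-4-[2-(TBS-oxy)ethyl]cyclohex-2-en-1-one
Product: 10 (4S,5S)-2-iodo-5-(triethylsilyloxy)-4-[2-(TBS-oxy)ethyl]cyclohex-2-en-1-one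
Conditions: I2, pyridine, CH2Cl2, 0 °C → rt
Reagents that add atoms: iodine, II
Why: Pyridine-mediated α-iodination of a cyclohexenone (addition–elimination) is general and too weakly basic to trigger loss of the C8 silyloxy group.

Step 7
Reactants: 11 2-bromoprop-2-en-1-ol
Product: 12 2-bromoallyl 4-methoxybenzyl ether
Conditions: NaH, PMBCl, Bu4NI (cat.), THF/DMF, 0 °C → rt
Reagents that add atoms: 4-methoxybenzyl chloride, COc1ccc(CCl)cc1
Why: Williamson etherification of the primary allylic alkoxide, under which the vinyl bromide is inert.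

Step 8
Reactants: 10 (4S,5S)-2-iodo-5-(triethylsilyloxy)-4-[2-(TBS-oxy)ethyl]cyclohex-2-en-1-one; 12 2-bromoallyl 4-methoxybenzyl ether
Product: 15 (4S,5S)-2-[3-(PMB-oxy)prop-1-en-2-yl]-5-(triethylsilyloxy)-4-[2-(TBS-oxy)ethyl]cyclohex-2-en-1-one, via alkenyllithium 13 (not isolated), via alkenylzinc chloride 14 (not isolated)
Conditions: 12, t-BuLi (2 equiv), Et2O, −78 °C; ZnCl2, THF, −78 → 0 °C; then 10, Pd2(dba)3 (cat.), P(2-furyl)3, THF/DMF, rt
Reagents that add atoms: none
Why: Bromine–lithium exchange and transmetalation give an alkenylzinc that should undergo Negishi coupling with the α-iodoenone (forming C4–C5) without adding to the ketone.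

Step 9
Reactants: 15 (4S,5S)-2-[3-(PMB-oxy)prop-1-en-2-yl]-5-(triethylsilyloxy)-4-[2-(TBS-oxy)ethyl]cyclohex-2-en-1-one
Product: 16 (1R,4S,5S)-2-[3-(PMB-oxy)prop-1-en-2-yl]-5-(triethylsilyloxy)-4-[2-(TBS-oxy)ethyl]cyclohex-2-en-1-ol (C10 OH cis to the C8 OTES)
Conditions: NaBH4, CeCl3·7H2O, MeOH, −78 °C
Reagents that add atoms: none
Why: Luche 1,2-reduction delivers hydride axially, so the temporary C10 hydroxyl should be pseudo-equatorial and cis to the equatorial C8 silyloxy group (as carvone gives cis-carveol), that is, on the face anti to the C7 side chain.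

Step 10
Reactants: 16 (1R,4S,5S)-2-[3-(PMB-oxy)prop-1-en-2-yl]-5-(triethylsilyloxy)-4-[2-(TBS-oxy)ethyl]cyclohex-2-en-1-ol
Product: 17 C5–C6 epoxide of 16, oxirane cis to the C10 hydroxyl and the C8 OTES, trans to the C7 side chain
Conditions: VO(acac)2 (cat.), t-BuOOH, CH2Cl2, 0 °C
Reagents that add atoms: tert-butyl hydroperoxide, CC(C)(C)OO
Why: Vanadium-catalysed hydroxyl-directed epoxidation should attack only the allylic C5=C6 bond and from the face of the C10 hydroxyl, which puts the C6 oxygen trans to the C7 side chain, an outcome that intermolecular nucleophilic epoxidation of 15 could not guarantee against the 1,3-related C8 substituent.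

Step 11
Reactants: 17 C5–C6 epoxy alcohol
Product: 18 C5–C6 epoxy ketone (C10 ketone, oxirane trans to the C7 side chain, C5 bearing the alkenyl group)
Conditions: Dess–Martin periodinane, NaHCO3, CH2Cl2, 0 °C → rt
Reagents that add atoms: none
Why: Buffered periodinane oxidation of the secondary carbinol restores the C10 ketone and erases the temporary stereocentre without opening the vinyl oxirane.

Step 12
Reactants: 18 C5–C6 epoxy ketone
Product: 19 all-trans 2-[3-(PMB-oxy)prop-1-en-2-yl]-3-hydroxy-5-(triethylsilyloxy)-4-[2-(TBS-oxy)ethyl]cyclohexan-1-one (C5 alkenyl, C6 OH, C7 arm and C8 OTES all equatorial)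
Conditions: SmI2 (2.2 equiv), THF/MeOH, −90 °C; pH 7 buffer
Reagents that add atoms: none
Why: Samarium diiodide reduction of an α,β-epoxy ketone cleaves the Cα–O bond at C5 and keeps the C6 oxygen, and α-protonation of the samarium enolate should leave the alkenyl group equatorial, trans to the C6 hydroxyl, which is also the thermodynamic arrangement.

Step 13
Reactants: 19 all-trans β-hydroxy ketone
Product: 20 all-trans 2-[3-(PMB-oxy)prop-1-en-2-yl]-3-(TBS-oxy)-5-(triethylsilyloxy)-4-[2-(TBS-oxy)ethyl]cyclohexan-1-one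
Conditions: TBSOTf, 2,6-lutidine, CH2Cl2, −78 °C
Reagents that add atoms: tert-butyldimethylsilyl triflate, CC(C)(C)[Si](C)(C)OS(=O)(=O)C(F)(F)F
Why: Low-temperature silylation with the silyl triflate and a hindered base caps the labile aldol hydroxyl before it can eliminate.

Step 14
Reactants: 20 all-trans silyloxy ketone; 21 vinylmagnesium bromide
Product: 22 1-vinyl-2-[3-(PMB-oxy)prop-1-en-2-yl]-3-(TBS-oxy)-5-(triethylsilyloxy)-4-[2-(TBS-oxy)ethyl]cyclohexan-1-ol (C10 OH axial and cis to the C5 alkenyl group; vinyl, alkenyl, OTBS, arm and OTES all equatorial)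
Conditions: CeCl3 (anhydrous), THF, −78 °C
Reagents that add atoms: none
Why: The weakly basic vinylcerium reagent should add to the enolisable ketone (organocerium 1,2-addition) from the equatorial direction, as Grignard reagents do with 2-substituted cyclohexanones, placing vinyl trans to the C5 alkenyl group and the hydroxyl axial.

Step 15
Reactants: 22 1-vinyl-2-alkenylcyclohexanol precursor
Product: 25 ten-membered C10 enol triflate (1(10),4-diene, both ring olefins ring-trans; C6 OTBS, C7 2-(TBS-oxy)ethyl, C8 OTES, C15 OPMB), via potassium alkoxide 23 (not isolated), via potassium enolate 24 (not isolated)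
Conditions: KH, 18-crown-6, THF, 0 °C → rt; then PhNTf2, −78 → 0 °C
Reagents that add atoms: N-phenylbis(trifluoromethanesulfonimide), O=S(=O)(N(c1ccccc1)S(=O)(=O)C(F)(F)F)C(F)(F)F
Why: KH with 18-crown-6 gives the C10 potassium alkoxide, which undergoes a charge-accelerated concerted [3,3]-sigmatropic shift through a chair transition state spanning C2=C1–C10–C5–C4=C3, so that C2–C3 forms as C5–C10 breaks. This is the anionic oxy-Cope rearrangement, closest in type to the ring expansion of trans-1,2-divinylcyclohexanols to (E)-cyclodec-5-enones with electrophilic trapping of the enolate. The ten-membered ring is formed not by end-to-end cyclisation but by four-atom ring expansion of the cyclohexane, the bond shared by the two allyl units being the one that is cut. No stereocentre is created (C5 and C10 become sp2 while C6, C7 and C8 are untouched), and the olefin geometries are set by the chair, in which the ring bonds C5–C6 and C10–C9 are equatorial and therefore end up anti to C3 and C2. The step needs the ring-trans/ring-trans diene, a single enolate regioisomer and intact silyl ethers: the trans-diequatorial alkenyl groups on a chair locked by three further equatorial substituents secure the first, the bond reorganisation itself the second, and the axial-O/equatorial-OSi (trans-1,3) relation of C10 to C6 and C8, which disfavours silyl migration, the third. O-Sulfonylation of the potassium enolate by N-phenyltriflimide at −78 °C in the absence of a proton source (KH, not an amide base) should keep the enolate on the C1 side and give the triflate with retention of geometry.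

Step 16
Reactants: 25 ten-membered C10 enol triflate
Product: 26 C10-methyl cyclodeca-1(10),4-diene (C14 installed; C6 OTBS, C7 2-(TBS-oxy)ethyl, C8 OTES, C15 OPMB)
Conditions: MeZnCl, Pd(PPh3)4 (cat.), THF, 0 °C → rt
Reagents that add atoms: methylzinc chloride, C[Zn]Cl
Why: Negishi cross-coupling of an enol triflate proceeds with retention of olefin geometry and tolerates silyl and PMB ethers.

Step 17
Reactants: 26 C10-methyl cyclodecadiene
Product: 27 C8,C12-diol (C6 OTBS and C15 OPMB retained)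
Conditions: HF·pyridine, pyridine, THF, 0 °C → rt
Reagents that add atoms: none
Why: Buffered HF·pyridine should cleave the secondary TES ether and the primary TBS ether much faster than the hindered secondary allylic TBS ether at C6 (selective desilylation), without acid strong enough to cyclise the 1,5-diene.

Step 18
Reactants: 27 C8,C12-diol
Product: 29 trans-fused 12,8-γ-lactone (C6 OTBS, C15 OPMB), via lactol 28 (not isolated)
Conditions: TEMPO (cat.), PhI(OAc)2, CH2Cl2, rt
Reagents that add atoms: none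
Why: The oxoammonium oxidant attacks only the primary C12 alcohol, and the aldehyde closes onto the C8 hydroxyl to a lactol that is oxidised on to the lactone (oxidative lactonisation of a 1,4-diol).

Step 19
Reactants: 29 trans-fused 12,8-γ-lactone
Product: 33 α-methylene-γ-lactone (C11=C13; C6 OTBS, C15 OPMB), via lithium enolate 30 (not isolated), via Mannich base 31 (not isolated), via ammonium iodide 32 (not isolated)
Conditions: LDA, THF, −78 °C; CH2=NMe2+ I−, −78 °C → rt; MeI, rt; aq. NaHCO3, rt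
Reagents that add atoms: N,N-dimethylmethyleneiminium iodide (Eschenmoser's salt), C=[N+](C)C.[I-]
Why: The lactone enolate, which has no β-leaving group, undergoes a Mannich reaction at C11, and quaternisation followed by mild base elimination gives the exocyclic methylene.

Step 20
Reactants: 33 α-methylene-γ-lactone
Product: 34 C15 primary allylic alcohol (C6 OTBS retained)
Conditions: DDQ, CH2Cl2/pH 7 buffer, 0 °C
Reagents that add atoms: none
Why: Oxidative cleavage of the PMB ether by DDQ under buffered conditions leaves the silyl ether, the diene and the methylene lactone untouched.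

Step 21
Reactants: 35 (tert-butyldimethylsilyloxy)acetaldehyde; 36 ethyl 2-(triphenylphosphoranylidene)propanoate
Product: 37 ethyl (E)-4-(TBS-oxy)-2-methylbut-2-enoate
Conditions: CH2Cl2, rt
Reagents that add atoms: none
Why: Wittig olefination with a stabilised α-methyl ylide gives the (E)-trisubstituted enoate.

Step 22
Reactants: 37 ethyl (E)-4-(TBS-oxy)-2-methylbut-2-enoate
Product: 38 (E)-4-(TBS-oxy)-2-methylbut-2-enoic acid
Conditions: LiOH, THF/H2O, rt; then aq. NaHSO4 to pH 4
Reagents that add atoms: lithium hydroxide, [Li+].[OH-]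
Why: Saponification of the ethyl ester leaves the primary TBS ether and the olefin geometry intact.

Step 23
Reactants: 34 C15 primary allylic alcohol; 38 (E)-4-(TBS-oxy)-2-methylbut-2-enoic acid
Product: 39 C15 (E)-4-(TBS-oxy)-2-methylbut-2-enoate of 34 (C6 OTBS retained)
Conditions: EDC·HCl, DMAP, CH2Cl2, 0 °C → rt
Reagents that add atoms: none
Why: Steglich esterification acylates the only free hydroxyl, the unhindered primary allylic C15 alcohol.

Step 24
Reactants: 39 bis-TBS ester
Product: 40 CNP0326626.1, (6R,7S,8S)-6-hydroxy-15-[(E)-4-hydroxy-2-methylbut-2-enoyloxy]germacra-1(10),4,11(13)-trien-12,8-olide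
Conditions: HF·pyridine, THF, 0 °C → rt
Reagents that add atoms: none
Why: Fluoride-mediated desilylation under mildly acidic conditions removes both TBS ethers while avoiding translactonisation to O6 and conjugate addition to the methylene lactone.

Compound list
1 | 4-(tert-butyldimethylsilyloxy)butanal | O=CCCCO[Si](C)(C)C(C)(C)C | starting material
2 | but-3-en-2-one | CC(=O)C=C | starting material
3 | (R)-2-[2-(TBS-oxy)ethyl]-5-oxohexanal | O=C[C@@H](CCO[Si](C)(C)C(C)(C)C)CCC(C)=O | intermediate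
4 | (R)-4-[2-(TBS-oxy)ethyl]cyclohex-2-en-1-one | O=C1C=C[C@@H](CCO[Si](C)(C)C(C)(C)C)CC1 | intermediate
5 | (3S,4R)-3-(pinacolboryl)-4-[2-(TBS-oxy)ethyl]cyclohexan-1-one | O=C1C[C@H](B2OC(C)(C)C(C)(C)O2)[C@@H](CCO[Si](C)(C)C(C)(C)C)CC1 | intermediate
6 | (3S,4R)-3-hydroxy-4-[2-(TBS-oxy)ethyl]cyclohexan-1-one | O=C1C[C@H](O)[C@@H](CCO[Si](C)(C)C(C)(C)C)CC1 | intermediate
7 | (3S,4R)-3-(triethylsilyloxy)-4-[2-(TBS-oxy)ethyl]cyclohexan-1-one | O=C1C[C@H](O[Si](CC)(CC)CC)[C@@H](CCO[Si](C)(C)C(C)(C)C)CC1 | intermediate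
8 | lithium enolate of 7 (enolate C10=C5, remote from OTES) | [Li+].[O-]C1=CC[C@H](CCO[Si](C)(C)C(C)(C)C)[C@@H](O[Si](CC)(CC)CC)C1 | intermediate
9 | (4S,5S)-5-(triethylsilyloxy)-4-[2-(TBS-oxy)ethyl]cyclohex-2-en-1-one | O=C1C[C@H](O[Si](CC)(CC)CC)[C@@H](CCO[Si](C)(C)C(C)(C)C)C=C1 | intermediate
10 | (4S,5S)-2-iodo-5-(triethylsilyloxy)-4-[2-(TBS-oxy)ethyl]cyclohex-2-en-1-one | O=C1C[C@H](O[Si](CC)(CC)CC)[C@@H](CCO[Si](C)(C)C(C)(C)C)C=C1I | intermediate
11 | 2-bromoprop-2-en-1-ol | OCC(Br)=C | starting material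
12 | 2-bromoallyl 4-methoxybenzyl ether | C=C(Br)COCc1ccc(OC)cc1 | intermediate
13 | [3-(PMB-oxy)prop-1-en-2-yl]lithium | [Li]C(=C)COCc1ccc(OC)cc1 | intermediate
14 | [3-(PMB-oxy)prop-1-en-2-yl]zinc chloride | Cl[Zn]C(=C)COCc1ccc(OC)cc1 | intermediate
15 | (4S,5S)-2-[3-(PMB-oxy)prop-1-en-2-yl]-5-(triethylsilyloxy)-4-[2-(TBS-oxy)ethyl]cyclohex-2-en-1-one | O=C1C[C@H](O[Si](CC)(CC)CC)[C@@H](CCO[Si](C)(C)C(C)(C)C)C=C1C(=C)COCc1ccc(OC)cc1 | intermediate
16 | (1R,4S,5S)-2-[3-(PMB-oxy)prop-1-en-2-yl]-5-(triethylsilyloxy)-4-[2-(TBS-oxy)ethyl]cyclohex-2-en-1-ol | O[C@@H]1C[C@H](O[Si](CC)(CC)CC)[C@@H](CCO[Si](C)(C)C(C)(C)C)C=C1C(=C)COCc1ccc(OC)cc1 | intermediate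
17 | 2,3-epoxide of 16 (germacrane C5–C6 oxirane cis to the C10 OH and C8 OTES, trans to the C7 arm) | O[C@@H]1C[C@H](O[Si](CC)(CC)CC)[C@@H](CCO[Si](C)(C)C(C)(C)C)[C@@H]2O[C@]12C(=C)COCc1ccc(OC)cc1 | intermediate
18 | C5–C6 epoxy ketone (C10 ketone of 17) | O=C1C[C@H](O[Si](CC)(CC)CC)[C@@H](CCO[Si](C)(C)C(C)(C)C)[C@@H]2O[C@]12C(=C)COCc1ccc(OC)cc1 | intermediate
19 | all-trans 2-[3-(PMB-oxy)prop-1-en-2-yl]-3-hydroxy-5-(triethylsilyloxy)-4-[2-(TBS-oxy)ethyl]cyclohexan-1-one | O=C1C[C@H](O[Si](CC)(CC)CC)[C@@H](CCO[Si](C)(C)C(C)(C)C)[C@H](O)[C@H]1C(=C)COCc1ccc(OC)cc1 | intermediate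
20 | all-trans 2-[3-(PMB-oxy)prop-1-en-2-yl]-3-(TBS-oxy)-5-(triethylsilyloxy)-4-[2-(TBS-oxy)ethyl]cyclohexan-1-one | O=C1C[C@H](O[Si](CC)(CC)CC)[C@@H](CCO[Si](C)(C)C(C)(C)C)[C@H](O[Si](C)(C)C(C)(C)C)[C@H]1C(=C)COCc1ccc(OC)cc1 | intermediate
21 | vinylmagnesium bromide | C=C[Mg]Br | starting material
22 | 1-vinyl-2-[3-(PMB-oxy)prop-1-en-2-yl]-3-(TBS-oxy)-5-(triethylsilyloxy)-4-[2-(TBS-oxy)ethyl]cyclohexan-1-ol (OH axial, cis to the C2 alkenyl group; all other ring substituents equatorial and mutually trans) | C=C[C@]1(O)C[C@H](O[Si](CC)(CC)CC)[C@@H](CCO[Si](C)(C)C(C)(C)C)[C@H](O[Si](C)(C)C(C)(C)C)[C@H]1C(=C)COCc1ccc(OC)cc1 | intermediate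
23 | potassium alkoxide of 22 | C=C[C@]1([O-])C[C@H](O[Si](CC)(CC)CC)[C@@H](CCO[Si](C)(C)C(C)(C)C)[C@H](O[Si](C)(C)C(C)(C)C)[C@H]1C(=C)COCc1ccc(OC)cc1.[K+] | intermediate
24 | potassium C1=C10 enolate of the ring-expanded cyclodeca-4-enone (both ring olefins ring-trans) | CC(C)(C)[Si](C)(C)OCC[C@@H]1[C@@H](O[Si](CC)(CC)CC)C/C([O-])=C/CC/C(COCc2ccc(OC)cc2)=C/[C@H]1O[Si](C)(C)C(C)(C)C.[K+] | intermediate
25 | ten-membered C10 enol triflate, 1(10),4-diene with both ring olefins ring-trans, C6 OTBS, C7 2-(TBS-oxy)ethyl, C8 OTES, C15 OPMB | CC(C)(C)[Si](C)(C)OCC[C@@H]1[C@@H](O[Si](CC)(CC)CC)C/C(OS(=O)(=O)C(F)(F)F)=C/CC/C(COCc2ccc(OC)cc2)=C/[C@H]1O[Si](C)(C)C(C)(C)C | intermediate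
26 | C10-methyl analogue of 25 (C14 in place of OTf) | CC(C)(C)[Si](C)(C)OCC[C@@H]1[C@@H](O[Si](CC)(CC)CC)C/C(C)=C/CC/C(COCc2ccc(OC)cc2)=C/[C@H]1O[Si](C)(C)C(C)(C)C | intermediate
27 | C8,C12-diol (C6 OTBS, C15 OPMB) | OCC[C@@H]1[C@@H](O)C/C(C)=C/CC/C(COCc2ccc(OC)cc2)=C/[C@H]1O[Si](C)(C)C(C)(C)C | intermediate
28 | 12,8-lactol (anomeric mixture) | C1C(O)O[C@H]2C/C(C)=C/CC/C(COCc3ccc(OC)cc3)=C/[C@@H](O[Si](C)(C)C(C)(C)C)[C@H]12 | intermediate
29 | trans-fused 12,8-γ-lactone (C6 OTBS, C15 OPMB) | C1C(=O)O[C@H]2C/C(C)=C/CC/C(COCc3ccc(OC)cc3)=C/[C@@H](O[Si](C)(C)C(C)(C)C)[C@H]12 | intermediate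
30 | lithium enolate of lactone 29 | C1=C([O-])O[C@H]2C/C(C)=C/CC/C(COCc3ccc(OC)cc3)=C/[C@@H](O[Si](C)(C)C(C)(C)C)[C@H]12.[Li+] | intermediate
31 | C11 (dimethylamino)methyl lactone (Mannich base) | CN(C)CC1C(=O)O[C@H]2C/C(C)=C/CC/C(COCc3ccc(OC)cc3)=C/[C@@H](O[Si](C)(C)C(C)(C)C)[C@H]12 | intermediate
32 | C11 (trimethylammonio)methyl lactone iodide | C[N+](C)(C)CC1C(=O)O[C@H]2C/C(C)=C/CC/C(COCc3ccc(OC)cc3)=C/[C@@H](O[Si](C)(C)C(C)(C)C)[C@H]12.[I-] | intermediate
33 | α-methylene-γ-lactone (C6 OTBS, C15 OPMB) | C=C1C(=O)O[C@H]2C/C(C)=C/CC/C(COCc3ccc(OC)cc3)=C/[C@@H](O[Si](C)(C)C(C)(C)C)[C@H]12 | intermediate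
34 | α-methylene-γ-lactone with free C15 OH (C6 OTBS) | C=C1C(=O)O[C@H]2C/C(C)=C/CC/C(CO)=C/[C@@H](O[Si](C)(C)C(C)(C)C)[C@H]12 | intermediate
35 | (tert-butyldimethylsilyloxy)acetaldehyde | O=CCO[Si](C)(C)C(C)(C)C | starting material
36 | ethyl 2-(triphenylphosphoranylidene)propanoate | CCOC(=O)C(C)=P(c1ccccc1)(c1ccccc1)c1ccccc1 | starting material
37 | ethyl (E)-4-(TBS-oxy)-2-methylbut-2-enoate | CCOC(=O)/C(C)=C/CO[Si](C)(C)C(C)(C)C | intermediate
38 | (E)-4-(TBS-oxy)-2-methylbut-2-enoic acid | OC(=O)/C(C)=C/CO[Si](C)(C)C(C)(C)C | intermediate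
39 | C15 (E)-4-(TBS-oxy)-2-methylbut-2-enoate of 34 (C6 OTBS) | C=C1C(=O)O[C@H]2C/C(C)=C/CC/C(COC(=O)/C(C)=C/CO[Si](C)(C)C(C)(C)C)=C/[C@@H](O[Si](C)(C)C(C)(C)C)[C@H]12 | intermediate
40 | CNP0326626.1, (6R,7S,8S)-6-hydroxy-15-[(E)-4-hydroxy-2-methylbut-2-enoyloxy]germacra-1(10),4,11(13)-trien-12,8-olide | C=C1C(=O)O[C@H]2C/C(C)=C/CC/C(COC(=O)/C(C)=C/CO)=C/[C@@H](O)[C@H]12 | target

Total step count: 24. Longest linear sequence: 21 steps (steps 1–6, 8–20, 23 and 24; steps 7, 21 and 22 prepare side fragments).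

Steps most likely to fail

Step 15. O-Sulfonylation of the hindered medium-ring potassium enolate may be slower than proton transfer, so that the enolate moves to the C9 side and expels the C8 silanolate, or the triflate may not survive isolation. The fallback sets out from 22: the same KH/18-crown-6 rearrangement is run, but enolate 24 is trapped with diethyl chlorophosphate, a harder and faster electrophile, to give the enol diethyl phosphate F1. F1 is then methylated with trimethylaluminium under Pd(PPh3)4 catalysis (enol phosphate cross-coupling), which comes back to the route at 26.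

Step 14. Facial selectivity may be poor, axial attack giving the cis-dialkenyl carbinol that would lead to a ring-cis olefin. The fallback sets out from 20: dimethylsulfoxonium methylide (NaH, DMSO/THF) adds reversibly and should close the spiro-epoxide F2 with the new C–C bond equatorial and the oxygen axial. Excess dimethylsulfonium methylide (Me3S+ I−, n-BuLi, THF) then opens the oxirane at its CH2 and eliminates dimethyl sulfide to give the allylic alcohol, which comes back to the route at 22.

Step 5. Regiocontrol of the enolisation may be lost; deprotonation at C9 would be followed by β-elimination of the silanolate and aromatisation. The fallback sets out from 4: alkaline hydrogen peroxide (Weitz–Scheffer epoxidation, anti to the C7 arm) gives the epoxy ketone F3, in which only C5 can be enolised. The same LDA/sulfinimidoyl chloride dehydrogenation gives the epoxy enone F4, samarium diiodide at −90 °C opens the epoxy ketone to the 5-hydroxy enone F5, and silylation with TESCl comes back to the route at 9.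

Further compounds
F1 | step 15 | ten-membered C10 enol diethyl phosphate (otherwise as 25) | CC(C)(C)[Si](C)(C)OCC[C@@H]1[C@@H](O[Si](CC)(CC)CC)C/C(OP(=O)(OCC)OCC)=C/CC/C(COCc2ccc(OC)cc2)=C/[C@H]1O[Si](C)(C)C(C)(C)C
F2 | step 14 | C10 spiro-epoxide of 20 (oxygen axial, CH2 equatorial) | C1O[C@]12C[C@H](O[Si](CC)(CC)CC)[C@@H](CCO[Si](C)(C)C(C)(C)C)[C@H](O[Si](C)(C)C(C)(C)C)[C@H]2C(=C)COCc1ccc(OC)cc1
F3 | step 5 | 2,3-epoxy-4-[2-(TBS-oxy)ethyl]cyclohexan-1-one (oxirane trans to the side chain) | O=C1[C@@H]2O[C@@H]2[C@@H](CCO[Si](C)(C)C(C)(C)C)CC1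
F4 | step 5 | 5,6-epoxy-4-[2-(TBS-oxy)ethyl]cyclohex-2-en-1-one | O=C1[C@@H]2O[C@@H]2[C@@H](CCO[Si](C)(C)C(C)(C)C)C=C1
F5 | step 5 | (4S,5S)-5-hydroxy-4-[2-(TBS-oxy)ethyl]cyclohex-2-en-1-one | O=C1C[C@H](O)[C@@H](CCO[Si](C)(C)C(C)(C)C)C=C1
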